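The benzene ring of the indenone is made last: its C5–C6 bond is disconnected, which leaves a cyclopentenone whose C3a=C7a double bond carries an isopropenyl group (C7, C6) and a 1-isobutyrylvinyl group (C4, C5). The feature exploited is that C5 and C6 are the only adjacent unsubstituted carbons of the benzene ring, so both triene termini are plain methylene groups. Heating this 2,3-divinylcyclopentenone closes the six-membered ring in one thermal six-electron electrocyclisation; two dehydrogenations (ring, then C2–C3) finish the target. The precursor comes from guaiazulene and a methylcyclopentenedione by conjugate addition, bromination, triflation and two vinyl cross-couplings, the ketone being unmasked only just before heating.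

Key step: step 9

Remark: guaiazulen-3-yl denotes 5-isopropyl-3,8-dimethylazulen-1-yl. The ring stereocentres are transient (the target has none), so all material is racemic with the trans isomer drawn as one enantiomer. The carbinol carbon of the stannane fragment is carried as a mixture of epimers until it is oxidised.

Step 1
Reactants: 1 3-methylcyclopent-2-en-1-one
Product: 2 4-methylcyclopent-4-ene-1,3-dione
Conditions: Pd(OH)2/C (5 mol%), tBuOOH (5 equiv), K2CO3 (0.25 equiv), CH2Cl2, 0 °C → rt
Reagents that add atoms: tert-butyl hydroperoxide, CC(C)(C)OO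
Why: Palladium-catalysed tert-butylperoxyl-radical oxidation of the γ-methylene group of an α,β-enone to the 1,4-enedione (peroxide formation then Kornblum–DeLaMare-type collapse); the ring CH2 next to the alkene should be attacked in preference to the methyl group and no stereocentre arises.

Step 2
Reactants: 2 4-methylcyclopent-4-ene-1,3-dione; 3 guaiazulene (7-isopropyl-1,4-dimethylazulene)
Product: 4 trans-4-(guaiazulen-3-yl)-5-methylcyclopentane-1,3-dione (largely enolised)
Conditions: AcOH/CH2Cl2 (1:4), rt, Ar, dark
Reagents that add atoms: none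
Why: Friedel–Crafts-type conjugate (Michael) addition in which the nucleophilic C3 of guaiazulene attacks the unsubstituted alkene carbon of the acid-activated enedione; both new stereocentres are α to a carbonyl and should equilibrate by enolisation to the more stable trans arrangement.

Step 3
Reactants: 4 trans-4-(guaiazulen-3-yl)-5-methylcyclopentane-1,3-dione
Product: 5 trans-2-bromo-4-(guaiazulen-3-yl)-5-methylcyclopentane-1,3-dione (enolised, one enol drawn)
Conditions: NBS (1.0 equiv), CH2Cl2, −40 → 0 °C, dark
Reagents that add atoms: N-bromosuccinimide, O=C1CCC(=O)N1Br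
Why: Electrophilic bromination of the enolised 1,3-dione at the carbon between the carbonyls, which should be much faster than attack on the azulene because its reactive 1- and 3-positions are both substituted; the ring stereocentres are not touched.

Step 4
Reactants: 5 trans-2-bromo-4-(guaiazulen-3-yl)-5-methylcyclopentane-1,3-dione
Product: 6 trans-2-bromo-4-(guaiazulen-3-yl)-5-methyl-3-oxocyclopent-1-en-1-yl trifluoromethanesulfonate
Conditions: Et3N (1.2 equiv), then Tf2O (1.05 equiv, slow addition), CH2Cl2, −78 °C
Reagents that add atoms: trifluoromethanesulfonic anhydride, O=S(=O)(OS(=O)(=O)C(F)(F)F)C(F)(F)F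
Why: O-Sulfonylation of the ambident 1,3-dione enolate (enol triflate formation), in which the oxygen beside the methyl-bearing carbon is less shielded than the one beside the azulenyl group with its peri-methyl, so the triflate should form there and leave the ketone next to the azulenyl carbon; no stereocentre is changed.

Step 5
Reactants: 7 4-methylpent-1-yn-3-ol (racemic)
Product: 8 4-methyl-2-(tributylstannyl)pent-1-en-3-ol (racemic)
Conditions: Bu3SnH (1.5 equiv), Mo(CO)3(CNtBu)3 (2 mol%), hydroquinone (cat.), THF, 55 °C
Reagents that add atoms: tributyltin hydride, CCCC[SnH](CCCC)CCCC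
Why: Molybdenum-catalysed hydrostannation of a terminal propargylic alcohol, which delivers tin to the internal carbon and hydrogen to the terminus and so gives the 1,1-disubstituted vinylstannane; the carbinol centre is that of racemic 7.

Step 6
Reactants: 6 trans-2-bromo-4-(guaiazulen-3-yl)-5-methyl-3-oxocyclopent-1-en-1-yl trifluoromethanesulfonate; 8 4-methyl-2-(tributylstannyl)pent-1-en-3-ol
Product: 9 trans-2-bromo-5-(guaiazulen-3-yl)-3-(3-hydroxy-4-methylpent-1-en-2-yl)-4-methylcyclopent-2-en-1-one (carbinol epimers)
Conditions: Pd2(dba)3 (2.5 mol%), AsPh3 (20 mol%), CuI (20 mol%), NMP, rt → 40 °C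
Reagents that add atoms: none
Why: Copper-co-catalysed Stille coupling in which oxidative addition should occur at the C–O bond of the vinylogous acyl triflate (electron-poor β-carbon) faster than at the α-C–Br bond, the copper salt speeding transmetallation of the hindered 1-substituted vinylstannane; the carbinol centre comes in uncontrolled from racemic 8 and is removed in step 8.

Step 7
Reactants: 9 trans-2-bromo-5-(guaiazulen-3-yl)-3-(3-hydroxy-4-methylpent-1-en-2-yl)-4-methylcyclopent-2-en-1-one; 10 isopropenylboronic acid pinacol ester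
Product: 11 trans-5-(guaiazulen-3-yl)-3-(3-hydroxy-4-methylpent-1-en-2-yl)-4-methyl-2-(prop-1-en-2-yl)cyclopent-2-en-1-one (carbinol epimers)
Conditions: Pd(OAc)2 (5 mol%), SPhos (10 mol%), K3PO4 (2 equiv), THF/H2O (10:1), 45 °C
Reagents that add atoms: none
Why: Suzuki–Miyaura coupling of the α-bromo enone with an unhindered alkenylboronate under a bulky biarylphosphine catalyst at mild temperature, which should leave the free alcohol, the enone and the azulene untouched and creates no stereocentre.

Step 8
Reactants: 11 trans-5-(guaiazulen-3-yl)-3-(3-hydroxy-4-methylpent-1-en-2-yl)-4-methyl-2-(prop-1-en-2-yl)cyclopent-2-en-1-one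
Product: 12 trans-5-(guaiazulen-3-yl)-4-methyl-3-(4-methyl-3-oxopent-1-en-2-yl)-2-(prop-1-en-2-yl)cyclopent-2-en-1-one
Conditions: Dess–Martin periodinane (1.3 equiv), CH2Cl2, 0 °C → rt; cold silica plug, used at once
Reagents that add atoms: none
Why: Dess–Martin oxidation of the secondary allylic alcohol to the α-methylene ketone under near-neutral conditions, which merges the carbinol epimers and unveils the barrier-lowering acyl group only now, so that the dimerisation-prone 2-acyl diene never meets a palladium catalyst or base.

Step 9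
Reactants: 12 trans-5-(guaiazulen-3-yl)-4-methyl-3-(4-methyl-3-oxopent-1-en-2-yl)-2-(prop-1-en-2-yl)cyclopent-2-en-1-one
Product: 13 trans-2-(guaiazulen-3-yl)-4-isobutyryl-3,7-dimethyl-2,3,5,6-tetrahydro-1H-inden-1-one
Conditions: degassed toluene (0.005 M), BHT (5 mol%), 100–110 °C, Ar, dark
Reagents that add atoms: none
Why: On heating, the cis-hexatriene C5=C4–C3a=C7a–C7=C6 (indenone numbering) should undergo a concerted thermal six-electron electrocyclisation through a boat-like transition state, forming the C5–C6 σ-bond and moving the double bonds to C3a=C4 and C7=C7a. The closest known reaction type is the thermal closure of 1,2-divinylcycloalkenes to ring-fused cyclohexa-1,3-dienes, eased here by the acyl group on the internal carbon C4 and by the unsubstituted CH2 termini. The six-membered ring closes in the disrotatory 6π mode; because both termini are CH2 no stereocentre is created, and the trans C2/C3 centres are not involved. The ring double bond holds the two vinyl groups cis, whereas the ring carbonyl is transoid to the acylvinyl group and the side-chain ketone sits on an internal triene carbon, so no 1-oxatriene exists and no 2H-pyran can form. The selectivity needed is therefore unimolecular closure over bimolecular hetero-Diels–Alder dimerisation or radical polymerisation of the α-methylene ketone, which high dilution, BHT and exclusion of oxygen should secure.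

Step 10
Reactants: 13 trans-2-(guaiazulen-3-yl)-4-isobutyryl-3,7-dimethyl-2,3,5,6-tetrahydro-1H-inden-1-one
Product: 14 trans-2-(guaiazulen-3-yl)-4-isobutyryl-3,7-dimethylindan-1-one
Conditions: activated MnO2 (15 equiv), CH2Cl2, rt
Reagents that add atoms: none
Why: Oxidative dehydrogenation (aromatisation) of the cyclohexa-1,3-diene, driven by formation of the benzene ring and effected by a mild heterogeneous oxidant that should spare the azulene; C2 and C3 keep their trans arrangement.

Step 11
Reactants: 14 trans-2-(guaiazulen-3-yl)-4-isobutyryl-3,7-dimethylindan-1-one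
Product: 16 2-(guaiazulen-3-yl)-4-isobutyryl-3,7-dimethyl-1H-inden-1-one, via 2-phenylselanyl indanone 15 (not isolated)
Conditions: LiN(SiMe3)2 (1.05 equiv), THF, −78 → −20 °C; PhSeBr (1.05 equiv), −78 °C; then AcOH, 30% H2O2, 0 °C → rt
Reagents that add atoms: none
Why: α-Selenenylation of the thermodynamic C2 enolate (C2–H, flanked by the carbonyl and the azulene, is far more acidic than the isobutyryl methine) should occur anti to the C3 methyl and so place selenium cis to H3, after which selenoxide syn-elimination can only give the C2=C3 double bond and erases both stereocentres.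

Compound list
1 | 3-methylcyclopent-2-en-1-one | CC1=CC(=O)CC1 | starting material
2 | 4-methylcyclopent-4-ene-1,3-dione | O=C1CC(=O)C(C)=C1 | intermediate
3 | guaiazulene (7-isopropyl-1,4-dimethylazulene) | c1cc(C)c2cc(C(C)C)ccc(C)c1-2 | starting material
4 | trans-4-(guaiazulen-3-yl)-5-methylcyclopentane-1,3-dione (racemic) | C[C@@H]1C(=O)CC(=O)[C@H]1c1cc(C)c2cc(C(C)C)ccc(C)c1-2 | intermediate
5 | trans-2-bromo-4-(guaiazulen-3-yl)-5-methylcyclopentane-1,3-dione (racemic, one enol tautomer drawn) | C[C@@H]1C(O)=C(Br)C(=O)[C@H]1c1cc(C)c2cc(C(C)C)ccc(C)c1-2 | intermediate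
6 | trans-2-bromo-4-(guaiazulen-3-yl)-5-methyl-3-oxocyclopent-1-en-1-yl trifluoromethanesulfonate (racemic) | C[C@@H]1C(OS(=O)(=O)C(F)(F)F)=C(Br)C(=O)[C@H]1c1cc(C)c2cc(C(C)C)ccc(C)c1-2 | intermediate
7 | 4-methylpent-1-yn-3-ol (racemic) | C#CC(O)C(C)C | starting material
8 | 4-methyl-2-(tributylstannyl)pent-1-en-3-ol (racemic) | C=C([Sn](CCCC)(CCCC)CCCC)C(O)C(C)C | intermediate
9 | trans-2-bromo-5-(guaiazulen-3-yl)-3-(3-hydroxy-4-methylpent-1-en-2-yl)-4-methylcyclopent-2-en-1-one (racemic, carbinol epimers) | C[C@@H]1C(C(=C)C(O)C(C)C)=C(Br)C(=O)[C@H]1c1cc(C)c2cc(C(C)C)ccc(C)c1-2 | intermediate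
10 | isopropenylboronic acid pinacol ester | C=C(C)B1OC(C)(C)C(C)(C)O1 | starting material
11 | trans-5-(guaiazulen-3-yl)-3-(3-hydroxy-4-methylpent-1-en-2-yl)-4-methyl-2-(prop-1-en-2-yl)cyclopent-2-en-1-one (racemic, carbinol epimers) | C[C@@H]1C(C(=C)C(O)C(C)C)=C(C(C)=C)C(=O)[C@H]1c1cc(C)c2cc(C(C)C)ccc(C)c1-2 | intermediate
12 | trans-5-(guaiazulen-3-yl)-4-methyl-3-(4-methyl-3-oxopent-1-en-2-yl)-2-(prop-1-en-2-yl)cyclopent-2-en-1-one (racemic) | C[C@@H]1C(C(=C)C(=O)C(C)C)=C(C(C)=C)C(=O)[C@H]1c1cc(C)c2cc(C(C)C)ccc(C)c1-2 | intermediate
13 | trans-2-(guaiazulen-3-yl)-4-isobutyryl-3,7-dimethyl-2,3,5,6-tetrahydro-1H-inden-1-one (racemic) | C[C@@H]1C2=C(C(=O)C(C)C)CCC(C)=C2C(=O)[C@H]1c1cc(C)c2cc(C(C)C)ccc(C)c1-2 | intermediate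
14 | trans-2-(guaiazulen-3-yl)-4-isobutyryl-3,7-dimethylindan-1-one (racemic) | C[C@@H]1c2c(C(=O)C(C)C)ccc(C)c2C(=O)[C@H]1c1cc(C)c2cc(C(C)C)ccc(C)c1-2 | intermediate
15 | 2-(guaiazulen-3-yl)-4-isobutyryl-3,7-dimethyl-2-(phenylselanyl)indan-1-one, selenium trans to the C3 methyl (racemic) | C[C@@H]1c2c(C(=O)C(C)C)ccc(C)c2C(=O)[C@@]1(c1cc(C)c2cc(C(C)C)ccc(C)c1-2)[Se]c1ccccc1 | intermediate
16 | 2-(guaiazulen-3-yl)-4-isobutyryl-3,7-dimethyl-1H-inden-1-one (CNP0225119.0) | CC1=C(c2cc(C)c3cc(C(C)C)ccc(C)c2-3)C(=O)c2c(C)ccc(C(=O)C(C)C)c21 | target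

Total step count: 11. Longest linear sequence: 10 steps (steps 1–4 and 6–11 from compound 1); step 5 is a one-step side branch.

Steps most likely to fail

Step 9. The unimolecular closure may be overtaken by bimolecular hetero-Diels–Alder dimerisation or polymerisation of the α-methylene ketone at the temperature the closure needs. The fallback closes the ring before the ketone exists. It sets out from 11, which has no enone in the side chain and can be heated harder (degassed o-xylene, 150 °C, BHT). This should give the cyclohexadiene carbinol trans-2-(guaiazulen-3-yl)-4-(1-hydroxy-2-methylpropyl)-3,7-dimethyl-2,3,5,6-tetrahydro-1H-inden-1-one F1. MnO2 in CH2Cl2 should aromatise it to trans-2-(guaiazulen-3-yl)-4-(1-hydroxy-2-methylpropyl)-3,7-dimethylindan-1-one F2. Dess–Martin oxidation of the benzylic alcohol then comes back to the route at 14.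

Step 4. Sulfonylation may spread over both enolate oxygens, and the wrong enol triflate cannot be corrected afterwards. The fallback replaces irreversible sulfonylation and cross-coupling by reversible enol ether formation and carbonyl addition. It sets out from 5. Acid-catalysed etherification (MeOH, HC(OMe)3, TsOH, 50 °C) should give trans-2-bromo-4-(guaiazulen-3-yl)-3-methoxy-5-methylcyclopent-2-en-1-one F3 beside its regioisomer trans-2-bromo-5-(guaiazulen-3-yl)-3-methoxy-4-methylcyclopent-2-en-1-one F4. After separation, F4 is returned to the equilibrating conditions, so all material can be funnelled into F3. The dilithio species from 8 (MeLi, 2 equiv, THF, −78 °C; anhydrous CeCl3) adds to the carbonyl of F3. Aqueous HCl work-up then effects a Stork–Danheiser transposition with loss of methanol, which comes back to the route at 9 and bypasses steps 4 and 6.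

Step 11. Selenenylation may stall at the congested quaternary C2 or take place syn to the C3 methyl, which leaves no syn hydrogen for elimination; the peroxide may also attack the azulene. The fallback uses a palladium-mediated dehydrosilylation without peroxide. It sets out from 14. Soft enolisation (Me3SiOTf, Et3N, CH2Cl2, 0 °C) should give the silyl enol ether 1-[2-(guaiazulen-3-yl)-1,4-dimethyl-3-(trimethylsilyloxy)-1H-inden-7-yl]-2-methylpropan-1-one F5. Pd(OAc)2 (1 equiv) in MeCN/DMSO at rt (Saegusa–Ito oxidation) then comes back to the route at 16.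

Further compounds
F1 | step 9 | trans-2-(guaiazulen-3-yl)-4-(1-hydroxy-2-methylpropyl)-3,7-dimethyl-2,3,5,6-tetrahydro-1H-inden-1-one | C[C@@H]1C2=C(C(O)C(C)C)CCC(C)=C2C(=O)[C@H]1c1cc(C)c2cc(C(C)C)ccc(C)c1-2
F2 | step 9 | trans-2-(guaiazulen-3-yl)-4-(1-hydroxy-2-methylpropyl)-3,7-dimethylindan-1-one | C[C@@H]1c2c(C(O)C(C)C)ccc(C)c2C(=O)[C@H]1c1cc(C)c2cc(C(C)C)ccc(C)c1-2
F3 | step 4 | trans-2-bromo-4-(guaiazulen-3-yl)-3-methoxy-5-methylcyclopent-2-en-1-one | C[C@@H]1C(=O)C(Br)=C(OC)[C@H]1c1cc(C)c2cc(C(C)C)ccc(C)c1-2
F4 | step 4 | trans-2-bromo-5-(guaiazulen-3-yl)-3-methoxy-4-methylcyclopent-2-en-1-one | C[C@@H]1C(OC)=C(Br)C(=O)[C@H]1c1cc(C)c2cc(C(C)C)ccc(C)c1-2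
F5 | step 11 | 1-[2-(guaiazulen-3-yl)-1,4-dimethyl-3-(trimethylsilyloxy)-1H-inden-7-yl]-2-methylpropan-1-one | C[C@@H]1c2c(C(=O)C(C)C)ccc(C)c2C(O[Si](C)(C)C)=C1c1cc(C)c2cc(C(C)C)ccc(C)c1-2
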